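**Retrosynthetic overview**

Numbering: C1 (quaternary, Me), C2, C3, C4 (OH, i-Pr), C5 (fusion CH), C6 (aroyloxy), C7, C8 (Me)=C9, C10 (isovaleryloxy). Ring A is the cyclopentane C1–C5 and ring B the cycloheptene C1, C5–C10.
Feature used: in ring B the allyl unit C8=C9–C10 lies between C7 and quaternary C1. The remaining atoms C7–C6(O)–C5–C1 are the skeleton of a 2-oxygenated diene whose C5=C1 alkene can sit inside ring A.
Late disconnections: the two esters; C10–O (allylic oxidation, then Luche reduction); C6–H (hydroxyl-directed hydride); C5–H (ketonisation of a C5=C6 silyl enol ether); the C8 methyl (from an ester carbon).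
Key disconnection: C7–C8 (vinylcarbene transfer to the enol-ether alkene) and C1–C10 (Cope rearrangement of the resulting cis-divinylcyclopropane).
Ring order: ring A first, by ozonolysis and aldol ring contraction of (R)-terpinen-4-ol, which supplies C4. Ring B second, in the key step.

Key step: step 8

Assumption: commercial (R)-(−)-terpinen-4-ol is used enantiopure, and Rh2(S-DOSP)4 is taken as the antipode matched to C4 by extrapolation from its sense of induction with styrenes and 1,1-disubstituted alkenes (it has to deliver the (1S,2R)-cyclopropane 12).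

**Step 1**
Reactants: 1 (R)-terpinen-4-ol
Product: 2 (R)-terpinen-4-ol triethylsilyl ether
Conditions: TESOTf, 2,6-lutidine, CH2Cl2, 0 °C
Reagents that add atoms: triethylsilyl triflate, CC[Si](CC)(CC)OS(=O)(=O)C(F)(F)F
Why: Silylation with a silyl triflate and a hindered pyridine is the standard way to cap a hindered tertiary alcohol, it leaves C4 untouched, and the free carbinol would otherwise invite retro-aldol cleavage in step 3 and O–H insertion or ylide formation in step 8.

**Step 2**
Reactants: 2 (R)-terpinen-4-ol triethylsilyl ether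
Product: 4 (R)-3-isopropyl-6-oxo-3-(triethylsilyloxy)heptanal, via ozonide 3 (not isolated)
Conditions: O3, CH2Cl2, −78 °C; then Me2S, −78 °C to rt
Reagents that add atoms: ozone, [O-][O+]=O
Why: Criegee ozonolysis with reductive work-up cleaves the only alkene to a methyl ketone (future C1) and an aldehyde (future C6), and neither the silyl ether nor C4 is affected.

**Step 3**
Reactants: 4 (R)-3-isopropyl-6-oxo-3-(triethylsilyloxy)heptanal
Product: 6 (S)-5-isopropyl-2-methyl-5-(triethylsilyloxy)cyclopent-1-ene-1-carbaldehyde, via aldol 5 (not isolated)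
Conditions: piperidine, AcOH (catalytic), toluene, 4 Å MS, 40 °C
Reagents that add atoms: none
Why: Enamine-mediated intramolecular aldol condensation, in which the amine condenses only with the aldehyde, so the aldehyde α-carbon (C5) attacks the methyl ketone (C1) as in the known ring contraction of limonene-type keto aldehydes; the fully substituted C4 speeds ring closure so that it should outrun β-loss of silanol, and water is lost from the free C1 hydroxyl rather than from the less basic silyl ether.

**Step 4**
Reactants: 6 (S)-5-isopropyl-2-methyl-5-(triethylsilyloxy)cyclopent-1-ene-1-carbaldehyde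
Product: 7 1-[(S)-5-isopropyl-2-methyl-5-(triethylsilyloxy)cyclopent-1-en-1-yl]ethan-1-ol (both carbinol epimers)
Conditions: MeMgBr, THF, −78 to 0 °C
Reagents that add atoms: methylmagnesium bromide, C[Mg]Br
Why: Grignard 1,2-addition to an enal whose β-carbon is fully substituted brings in C7, and the new carbinol centre needs no control because step 5 removes it.

**Step 5**
Reactants: 7 1-[(S)-5-isopropyl-2-methyl-5-(triethylsilyloxy)cyclopent-1-en-1-yl]ethan-1-ol
Product: 8 1-[(S)-5-isopropyl-2-methyl-5-(triethylsilyloxy)cyclopent-1-en-1-yl]ethan-1-one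
Conditions: Dess–Martin periodinane, CH2Cl2, 0 °C to rt
Reagents that add atoms: none
Why: Dess–Martin oxidation converts the hindered secondary allylic alcohol into the methyl enone under nearly neutral conditions that the tertiary silyl ether tolerates.

**Step 6**
Reactants: 8 1-[(S)-5-isopropyl-2-methyl-5-(triethylsilyloxy)cyclopent-1-en-1-yl]ethan-1-one
Product: 9 (S)-1-[1-(tert-butyldimethylsilyloxy)vinyl]-5-isopropyl-2-methyl-5-(triethylsilyloxy)cyclopent-1-ene
Conditions: TBSOTf, Et3N, CH2Cl2, −78 to 0 °C
Reagents that add atoms: tert-butyldimethylsilyl triflate, CC(C)(C)[Si](C)(C)OS(=O)(=O)C(F)(F)F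
Why: Soft enolisation and O-silylation of a methyl enone gives the cross-conjugated 2-silyloxydiene, because the acetyl CH3 is the only α-position (C5 carries no hydrogen) and γ-deprotonation is disfavoured in an acetyl group twisted out of conjugation.

**Step 7**
Reactants: 10 methyl but-3-enoate
Product: 11 methyl 2-diazobut-3-enoate
Conditions: p-ABSA, DBU, MeCN, 0 °C; rapid cold filtration through silica, used at once
Reagents that add atoms: 4-acetamidobenzenesulfonyl azide, CC(=O)Nc1ccc(cc1)S(=O)(=O)N=[N+]=[N-]
Why: Regitz diazo transfer to the doubly activated (allylic and α-ester) CH2 gives the vinyldiazoacetate, which is kept cold and used directly because it slowly closes to a pyrazole.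

**Step 8**
Reactants: 9 (S)-1-[1-(tert-butyldimethylsilyloxy)vinyl]-5-isopropyl-2-methyl-5-(triethylsilyloxy)cyclopent-1-ene; 11 methyl 2-diazobut-3-enoate
Product: 13 (1R,4S)-hydroazulene ester (C8 CO2Me; C8=C9; C5=C6 TBS enol ether; C4 OTES; C1 methyl on the face opposite to the C4 oxygen), via divinylcyclopropane 12 (not isolated)
Conditions: Rh2(S-DOSP)4 (1 mol%), hexanes, −40 °C to rt, slow addition of cold 11; then toluene, 80–110 °C
Reagents that add atoms: none
Why: Rh2(S-DOSP)4 (a carboxylate dimer of divalent rhodium) takes N2 out of 11 and the donor/acceptor vinylcarbenoid adds in a concerted, asynchronous way across the terminal alkene C6=C7 of 9 (bonds C7–C8 and C6–C8), after which the cis-divinylcyclopropane 12 undergoes a [3,3] shift that makes C1–C10, breaks C6–C8 and leaves C8=C9 and the C5=C6 silyl enol ether. The closest known reaction type is the tandem cyclopropanation/Cope rearrangement (formal (4+3) cycloaddition) of vinyldiazoacetates with dienes, which is established for 2-silyloxydienes, for ring-embedded diene termini and for termini that become quaternary carbons. Ring B is closed by expansion of the three-membered ring through the endo boat transition state, the only geometry that gives two Z alkenes in a seven-membered ring. C1 is the only new stereocentre that survives: C10 can reach C5=C1 only on the face on which C8 sits, so C1 follows stereospecifically from C6 of 12, and C6 is fixed by the enol-ether face that the catalyst selects, here matched with the substrate because bonding syn to the slim C4–O bond avoids the isopropyl group on the other face. The step needs attack at C6=C7 and not at tetrasubstituted C5=C1 (secured by the silyloxy donor and the free CH2 terminus), attack at the carbene carbon and not at the vinyl terminus (favoured by hydrocarbon solvent, the prolinate catalyst and slow addition), and vinyl cis to cyclopentenyl (the usual placement of an unsaturated alkene substituent next to the donor group; a trans isomer can still funnel through because the C6–C8 bond, flanked by the OSi donor and the ester acceptor, epimerises on heating). The C1 methyl points into the boat toward C7H2, so the rearrangement is completed by warming in toluene.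

**Step 9**
Reactants: 13 (1R,4S)-hydroazulene ester
Product: 14 (1R,4S)-C8-hydroxymethyl hydroazulene (enol ether and TES ether retained)
Conditions: i-Bu2AlH (2.5 equiv), CH2Cl2, −78 °C; aqueous work-up
Reagents that add atoms: none
Why: 1,2-Reduction of an α,β-unsaturated ester with i-Bu2AlH stops cleanly at the allylic alcohol, and both silyl groups survive at low temperature.

**Step 10**
Reactants: 14 (1R,4S)-C8-hydroxymethyl hydroazulene
Product: 16 (1R,4S)-C8-methyl hydroazulene (C5=C6 TBS enol ether; C4 OTES), via mesylate 15 (not isolated)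
Conditions: MsCl, Et3N, THF, −40 °C; then LiEt3BH, −40 to 0 °C
Reagents that add atoms: none
Why: Sulfonylation followed by SN2 hydride displacement at the primary allylic carbon turns the former ester carbon into the C8 methyl without moving C8=C9, and the non-acidic medium protects the enol ether and the vinylogously activated C4–O bond.

**Step 11**
Reactants: 16 (1R,4S)-C8-methyl hydroazulene
Product: 18 (1R,4S,5R)-4-hydroxy-6-ketone (trans-fused; H5 syn to the C4 hydroxyl), via TES ketone 17 (not isolated)
Conditions: TBAF, AcOH (1:1), THF, −20 °C; then HF·pyridine, 0 °C to rt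
Reagents that add atoms: none
Why: Fluoride-induced cleavage of the silyl enol ether under acetic acid buffering frees the enol(ate) without the strong acid that would ionise C4–O (the pathway exploited in Stork–Danheiser transpositions), C5 should then be protonated on the face that carries only the C4 oxygen and C10H2 because the other face is covered by the C1 methyl and the isopropyl group, and HF·pyridine removes the tertiary TES ether without base, so C5 is not epimerised and no retro-aldol cleavage starts.

**Step 12**
Reactants: 18 (1R,4S,5R)-4-hydroxy-6-ketone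
Product: 19 (1R,4S,5S,6R)-4,6-diol (H5 and H6 syn to the C4 hydroxyl; C6 hydroxyl on the face of the C1 methyl)
Conditions: Me4NBH(OAc)3, MeCN/AcOH (1:1), −30 °C
Reagents that add atoms: none
Why: In this Evans–Saksena reduction the C4 hydroxyl replaces an acetate on boron and hydride is delivered internally to the C6 carbonyl from the face of the C4 oxygen, which is also the face remote from the syn-axial C1 methyl and the isopropyl group, so the anti 1,3-diol results while the weakly acidic medium leaves C5 and the β,γ-alkene where they are.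

**Step 13**
Reactants: 20 4-hydroxybenzoic acid
Product: 22 4-(tert-butyldimethylsilyloxy)benzoic acid, via bis-silyl compound 21 (not isolated)
Conditions: TBSCl (2.2 equiv), imidazole, DMF, rt; then THF/H2O/AcOH, rt
Reagents that add atoms: tert-butyldimethylsilyl chloride, CC(C)(C)[Si](C)(C)Cl
Why: Exhaustive silylation followed by selective hydrolysis works because a silyl ester is far more labile to water than an aryl silyl ether.

**Step 14**
Reactants: 19 (1R,4S,5S,6R)-4,6-diol; 22 4-(tert-butyldimethylsilyloxy)benzoic acid
Product: 23 (1R,4S,5S,6R)-6-O-[4-(tert-butyldimethylsilyloxy)benzoyl] diol monoester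
Conditions: DCC, DMAP, toluene, rt to 60 °C
Reagents that add atoms: none
Why: Steglich esterification acylates the secondary C6 hydroxyl only, since the tertiary C4 hydroxyl next to the isopropyl group is inert under these conditions, and no stereocentre is touched.

**Step 15**
Reactants: 23 (1R,4S,5S,6R)-6-O-aroyl monoester
Product: 24 (1S,4S,5S,6R)-10-oxo enone (C10=O conjugated with C8=C9)
Conditions: CrO3, 3,5-dimethylpyrazole, CH2Cl2, −20 °C
Reagents that add atoms: chromium trioxide, O=[Cr](=O)=O
Why: Allylic oxidation with the CrO3–3,5-dimethylpyrazole complex converts the CH2 attached to the CH end of a 1-methylcycloalkene into the β-methyl enone, and here C7 is deactivated by the neighbouring electron-withdrawing aroyloxy group and the C8 methyl is primary, so C10 should react although it is neopentyl.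

**Step 16**
Reactants: 24 (1S,4S,5S,6R)-10-oxo enone
Product: 25 (1S,4S,5S,6R,10S)-10-hydroxy compound (C10 hydroxyl cis to the C1 methyl)
Conditions: NaBH4, CeCl3·7H2O, MeOH, −40 °C
Reagents that add atoms: none
Why: Luche reduction is 1,2-selective and leaves the esters alone, and hydride approaches C10 anti to the adjacent C1 methyl, so the new hydroxyl ends cis to that methyl, as is usual for ketones next to an angular methyl group.

**Step 17**
Reactants: 25 (1S,4S,5S,6R,10S)-10-hydroxy compound
Product: 26 (1S,4S,5S,6R,10S)-10-O-isovaleryl-6-O-[4-(tert-butyldimethylsilyloxy)benzoyl] diester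
Conditions: isovaleryl chloride, Et3N, DMAP, CH2Cl2, 0 °C to rt
Reagents that add atoms: isovaleryl chloride, CC(C)CC(=O)Cl
Why: DMAP-catalysed acylation esterifies the secondary allylic C10 hydroxyl with retention, while the tertiary C4 hydroxyl again stays free.

**Step 18**
Reactants: 26 (1S,4S,5S,6R,10S)-diester
Product: 27 target CNP0086724.2
Conditions: TBAF, AcOH, THF, 0 °C
Reagents that add atoms: none
Why: Buffered fluoride cleaves an aryl silyl ether within minutes, and the acetic acid keeps the phenoxide from attacking or shifting the two esters.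

**Compound list**

1 | (R)-(−)-terpinen-4-ol | CC1=CC[C@@](O)(C(C)C)CC1 | starting material
2 | (R)-terpinen-4-ol triethylsilyl ether | CC1=CC[C@@](O[Si](CC)(CC)CC)(C(C)C)CC1 | intermediate
3 | ozonide of 2 (1,2,4-trioxolane, not isolated) | CC12CC[C@](O[Si](CC)(CC)CC)(C(C)C)CC(OO1)O2 | intermediate
4 | (R)-3-isopropyl-6-oxo-3-(triethylsilyloxy)heptanal | CC(=O)CC[C@](O[Si](CC)(CC)CC)(C(C)C)CC=O | intermediate
5 | aldol, 2-hydroxy-5-isopropyl-2-methyl-5-(triethylsilyloxy)cyclopentanecarbaldehyde (not isolated) | O=CC1C(C)(O)CC[C@]1(O[Si](CC)(CC)CC)C(C)C | intermediate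
6 | (S)-5-isopropyl-2-methyl-5-(triethylsilyloxy)cyclopent-1-ene-1-carbaldehyde | O=CC1=C(C)CC[C@]1(O[Si](CC)(CC)CC)C(C)C | intermediate
7 | 1-[(S)-5-isopropyl-2-methyl-5-(triethylsilyloxy)cyclopent-1-en-1-yl]ethan-1-ol (carbinol epimers) | CC(O)C1=C(C)CC[C@]1(O[Si](CC)(CC)CC)C(C)C | intermediate
8 | 1-[(S)-5-isopropyl-2-methyl-5-(triethylsilyloxy)cyclopent-1-en-1-yl]ethan-1-one | CC(=O)C1=C(C)CC[C@]1(O[Si](CC)(CC)CC)C(C)C | intermediate
9 | silyloxydiene, (S)-1-[1-(TBSO)vinyl]-5-isopropyl-2-methyl-5-(TESO)cyclopent-1-ene | C=C(O[Si](C)(C)C(C)(C)C)C1=C(C)CC[C@]1(O[Si](CC)(CC)CC)C(C)C | intermediate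
10 | methyl but-3-enoate | C=CCC(=O)OC | starting material
11 | methyl 2-diazobut-3-enoate | C=CC(=[N+]=[N-])C(=O)OC | intermediate
12 | methyl (1S,2R)-2-(TBSO)-2-[(S)-5-isopropyl-2-methyl-5-(TESO)cyclopent-1-en-1-yl]-1-vinylcyclopropane-1-carboxylate (vinyl cis to cyclopentenyl, not isolated) | COC(=O)[C@]1(C=C)C[C@@]1(O[Si](C)(C)C(C)(C)C)C2=C(C)CC[C@]2(O[Si](CC)(CC)CC)C(C)C | intermediate
13 | (1R,4S)-hydroazulene ester with C5=C6 TBS enol ether | COC(=O)C1=CC[C@@]2(C)CC[C@](O[Si](CC)(CC)CC)(C(C)C)C2=C(O[Si](C)(C)C(C)(C)C)C1 | intermediate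
14 | (1R,4S)-C8-hydroxymethyl hydroazulene | OCC1=CC[C@@]2(C)CC[C@](O[Si](CC)(CC)CC)(C(C)C)C2=C(O[Si](C)(C)C(C)(C)C)C1 | intermediate
15 | allylic mesylate of 14 (not isolated) | CS(=O)(=O)OCC1=CC[C@@]2(C)CC[C@](O[Si](CC)(CC)CC)(C(C)C)C2=C(O[Si](C)(C)C(C)(C)C)C1 | intermediate
16 | (1R,4S)-C8-methyl hydroazulene, bis-silyl | CC1=CC[C@@]2(C)CC[C@](O[Si](CC)(CC)CC)(C(C)C)C2=C(O[Si](C)(C)C(C)(C)C)C1 | intermediate
17 | (1R,4S,5R)-4-(triethylsilyloxy)-6-ketone (not isolated) | CC1=CC[C@@]2(C)CC[C@](O[Si](CC)(CC)CC)(C(C)C)[C@@H]2C(=O)C1 | intermediate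
18 | (1R,4S,5R)-4-hydroxy-6-ketone, trans-fused | CC1=CC[C@@]2(C)CC[C@](O)(C(C)C)[C@@H]2C(=O)C1 | intermediate
19 | (1R,4S,5S,6R)-4,6-diol | CC1=CC[C@@]2(C)CC[C@](O)(C(C)C)[C@@H]2[C@H](O)C1 | intermediate
20 | 4-hydroxybenzoic acid | OC(=O)c1ccc(O)cc1 | starting material
21 | tert-butyldimethylsilyl 4-(tert-butyldimethylsilyloxy)benzoate (not isolated) | CC(C)(C)[Si](C)(C)OC(=O)c1ccc(O[Si](C)(C)C(C)(C)C)cc1 | intermediate
22 | 4-(tert-butyldimethylsilyloxy)benzoic acid | OC(=O)c1ccc(O[Si](C)(C)C(C)(C)C)cc1 | intermediate
23 | (1R,4S,5S,6R)-6-O-[4-(TBSO)benzoyl] monoester | CC1=CC[C@@]2(C)CC[C@](O)(C(C)C)[C@@H]2[C@H](OC(=O)c2ccc(O[Si](C)(C)C(C)(C)C)cc2)C1 | intermediate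
24 | (1S,4S,5S,6R)-10-oxo enone | CC1=CC(=O)[C@@]2(C)CC[C@](O)(C(C)C)[C@@H]2[C@H](OC(=O)c2ccc(O[Si](C)(C)C(C)(C)C)cc2)C1 | intermediate
25 | (1S,4S,5S,6R,10S)-10-hydroxy compound | CC1=C[C@H](O)[C@@]2(C)CC[C@](O)(C(C)C)[C@@H]2[C@H](OC(=O)c2ccc(O[Si](C)(C)C(C)(C)C)cc2)C1 | intermediate
26 | (1S,4S,5S,6R,10S)-10-O-isovaleryl-6-O-[4-(TBSO)benzoyl] diester | CC1=C[C@H](OC(=O)CC(C)C)[C@@]2(C)CC[C@](O)(C(C)C)[C@@H]2[C@H](OC(=O)c2ccc(O[Si](C)(C)C(C)(C)C)cc2)C1 | intermediate
27 | CNP0086724.2, (1S,4S,5S,6R,10S) | CC1=C[C@H](OC(=O)CC(C)C)[C@@]2(C)CC[C@](O)(C(C)C)[C@@H]2[C@H](OC(=O)c2ccc(O)cc2)C1 | target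

Total step count: 18. Longest linear sequence: 16 (steps 1–6, 8–12 and 14–18).

**Steps most likely to fail**

**Step 8.**
- What may go wrong:
  - The silyl enol ether may attack the vinyl terminus of the carbenoid instead of the carbene carbon.
  - 11 may cyclise to a pyrazole before it is consumed.
  - A trans-divinylcyclopropane may form that rearranges only sluggishly.
  - Facial selectivity may be poor if the catalyst and the C4 centre turn out mismatched.

**Step 11.**
- What may go wrong:
  - The C4 oxygen may be lost by vinylogous ionisation or β-elimination while the enol(ate) is present.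
  - C5 may be protonated from the methyl/isopropyl face.
  - C5 may later epimerise to the cis-fused ketone, which is probably the more stable one.
- Fallback: both hydrogens are delivered by hydroxyl-directed hydrogenation, so neither an enol nor a ketone intervenes.
  - Setting out from 13, HF·pyridine in a large excess of pyridine at 0 °C should remove the more labile TES group first and give the hydroxy enol ether F1.
  - Hydrogenation with [Ir(cod)(PCy3)(py)]PF6 and H2 in CH2Cl2 should add H5 and H6 on the face of the C4 hydroxyl. The electron-poor, remote enoate alkene should be spared. The product is the saturated silyl ether F2.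
  - i-Bu2AlH should give the allylic alcohol F3.
  - MsCl and Et3N should give the primary mesylate F4.
  - LiEt3BH should give the C8-methyl silyl ether F5.
  - TBAF then frees the C6 hydroxyl, so the route is rejoined at 19.

**Step 15.**
- What may go wrong:
  - Hydrogen may be abstracted at C7 or at the C8 methyl instead of at neopentyl C10.
  - The allylic system may transpose, placing oxygen at C9 or C7.
  - Over-oxidation may occur.
- Fallback: the regiochemistry is dictated by an epoxide instead of by C–H selectivity.
  - Setting out from 23, mCPBA should give the 8,9-epoxide F6; either face serves.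
  - PhSeSePh and NaBH4 in EtOH should open it at the less substituted C9 to give the hydroxy selenide F7.
  - H2O2 should give the selenoxide F8. It can eliminate only toward C10, the single neighbouring carbon that bears hydrogen, and should give the tertiary allylic alcohol F9.
  - Pyridinium chlorochromate (C5H5NH[CrO3Cl]) then effects the Babler–Dauben oxidative 1,3-transposition to the enone, so the route is rejoined at 24.

**Further compounds**

F1 | step 11 | (1R,4S)-4-hydroxy hydroazulene ester with C5=C6 TBS enol ether | COC(=O)C1=CC[C@@]2(C)CC[C@](O)(C(C)C)C2=C(O[Si](C)(C)C(C)(C)C)C1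
F2 | step 11 | 5,6-dihydro ester, C6 OTBS, H5 and H6 syn to the C4 hydroxyl | COC(=O)C1=CC[C@@]2(C)CC[C@](O)(C(C)C)[C@@H]2[C@H](O[Si](C)(C)C(C)(C)C)C1
F3 | step 11 | C8-hydroxymethyl compound from F2 | OCC1=CC[C@@]2(C)CC[C@](O)(C(C)C)[C@@H]2[C@H](O[Si](C)(C)C(C)(C)C)C1
F4 | step 11 | primary allylic mesylate of F3 | CS(=O)(=O)OCC1=CC[C@@]2(C)CC[C@](O)(C(C)C)[C@@H]2[C@H](O[Si](C)(C)C(C)(C)C)C1
F5 | step 11 | 6-O-TBS ether of diol 19 | CC1=CC[C@@]2(C)CC[C@](O)(C(C)C)[C@@H]2[C@H](O[Si](C)(C)C(C)(C)C)C1
F6 | step 15 | 8,9-epoxide of 23 | CC12OC1C[C@@]3(C)CC[C@](O)(C(C)C)[C@@H]3[C@H](OC(=O)c4ccc(O[Si](C)(C)C(C)(C)C)cc4)C2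
F7 | step 15 | 8-hydroxy-9-phenylselanyl compound | CC1(O)C([Se]c2ccccc2)C[C@@]3(C)CC[C@](O)(C(C)C)[C@@H]3[C@H](OC(=O)c4ccc(O[Si](C)(C)C(C)(C)C)cc4)C1
F8 | step 15 | selenoxide of F7 | CC1(O)C([Se](=O)c2ccccc2)C[C@@]3(C)CC[C@](O)(C(C)C)[C@@H]3[C@H](OC(=O)c4ccc(O[Si](C)(C)C(C)(C)C)cc4)C1
F9 | step 15 | 8-hydroxy-9,10-ene (tertiary allylic alcohol) | CC1(O)C=C[C@@]3(C)CC[C@](O)(C(C)C)[C@@H]3[C@H](OC(=O)c4ccc(O[Si](C)(C)C(C)(C)C)cc4)C1
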